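## Retrosynthetic overview
1. Target ⇒ Δ4‑dioxene acid by face‑selective diimide reduction, which sets C4. The O–O bond survives and no hydroperoxide is used.
2. Dioxene (the only ring, closed in a single event) ⇒ acyclic (3E,5E)‑3,5‑dienoic acid + singlet O2 by [4+2], as in the proposed biogenesis. C3 and the quaternary C6 arise together from the alkene geometry.
3. Dienoic acid ⇒ C4–C5 Negishi coupling. One partner is an alkenylalane from carboalumination of a terminal alkyne (installs C6‑CH3 and 5E). The other is (E)‑4‑iodopent‑3‑enoic acid from pent‑3‑yn‑1‑ol (gives 3E).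
4. Alkyne ⇒ acetylide + primary iodide. C8 and C12 come from two chiral‑pool bromides joined at C9–C10 under Cu catalysis. The phenyl end comes from styrene cross‑metathesis/hydrogenation.

Assumption: locants follow the parent acid, (3S,4S,6R,8R,12S)‑3,6‑epidioxy‑4,6,8,12‑tetramethyl‑16‑phenylhexadecanoic acid, and both commercial chiral bromides are taken as ≥98 % ee.

## Route

Step 1
Reactants: 1 (S)-citronellyl bromide [(6S)-8-bromo-2,6-dimethyloct-2-ene]; 2 (S)-3-bromo-2-methylpropan-1-ol
Product: 5 (2R,6R)-2,6,10-trimethylundec-9-en-1-ol, via citronellylmagnesium bromide 3 (not isolated), via chloromagnesium bromoalkoxide 4 (not isolated)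
Conditions: 1 (1.3 equiv), Mg, THF, 45 °C; separately 2, MeMgCl (1.0 equiv), THF, −30 °C; combine, Li2CuCl4 (5 mol %), NMP (4 equiv), 0 °C → rt; 1 M HCl
Reagents that add atoms: none
Why: Cu‑catalysed (Kochi–Schlosser) sp3–sp3 Grignard cross‑coupling with the OH masked in situ as its magnesium alkoxide; C8 and C12 of the target come unchanged from the chiral pool because neither stereogenic carbon is a reacting centre.

Step 2
Reactants: 5 (2R,6R)-2,6,10-trimethylundec-9-en-1-ol; 6 styrene
Product: 8 (2R,6S)-2,6-dimethyl-10-phenyldecan-1-ol, via styrenyl metathesis product 7 (not isolated)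
Conditions: Grubbs II (3 mol %), 6 (3 equiv), ClCH2CH2Cl, 45 °C, Ar sweep; then H2 (7 bar), 70 °C, same pot
Reagents that add atoms: none
Why: Olefin cross‑metathesis of the prenyl terminus with styrene is driven by loss of isobutene and is followed by tandem hydrogenation with the Ru hydride formed from the same catalyst charge; no stereocentre is touched (the C12 descriptor changes only through CIP priorities).

Step 3
Reactants: 8 (2R,6S)-2,6-dimethyl-10-phenyldecan-1-ol
Product: 9 [(5S,9R)-10-iodo-5,9-dimethyldecyl]benzene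
Conditions: I2, PPh3, imidazole, CH2Cl2, 0 °C → rt
Reagents that add atoms: iodine, II
Why: Appel (Garegg–Samuelsson) iodination of a primary alcohol through the alkoxyphosphonium salt; substitution occurs at CH2, so C8 is untouched.

Step 4
Reactants: 9 [(5S,9R)-10-iodo-5,9-dimethyldecyl]benzene
Product: 10 [(5S,9R)-5,9-dimethyldodec-11-yn-1-yl]benzene
Conditions: lithium acetylide–ethylenediamine (2 equiv), DMSO, 10 °C → rt
Reagents that add atoms: lithium acetylide–ethylenediamine complex, [Li+].[C-]#C.NCCN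
Why: SN2 alkynylation of a primary iodide in a dipolar aprotic solvent brings in C6 and C5 without affecting the β‑stereocentre.

Step 5
Reactants: 11 pent-3-yn-1-ol
Product: 13 (E)-4-iodopent-3-en-1-ol, via alkenylzirconocene chloride 12 (not isolated)
Conditions: Cp2Zr(H)Cl (2.6 equiv), THF, rt → 40 °C; I2, 0 °C; dilute HCl
Reagents that add atoms: iodine, II
Why: Hydrozirconation–iodinolysis, in which the first equivalent of Schwartz reagent only zirconates the OH, the second adds H–Zr syn across the alkyne, and excess reagent equilibrates Zr to the less hindered methyl‑bearing carbon (ca. 9:1, minor regioisomer removed on silica), so iodinolysis with retention gives the E‑2‑iodoalkene needed for the 3E bond.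

Step 6
Reactants: 13 (E)-4-iodopent-3-en-1-ol
Product: 14 (E)-4-iodopent-3-enoic acid
Conditions: CrO3, H2SO4, H2O (Jones), acetone, 0 °C
Reagents that add atoms: water (aqueous Jones reagent), O
Why: Jones oxidation of a homoallylic alcohol via the aldehyde hydrate gives the β,γ‑unsaturated acid under acidic conditions, so the double bond neither migrates nor isomerises and the vinyl iodide is inert.

Step 7
Reactants: 10 [(5S,9R)-5,9-dimethyldodec-11-yn-1-yl]benzene; 14 (E)-4-iodopent-3-enoic acid
Product: 17 (3E,5E,8R,12S)-4,6,8,12-tetramethyl-16-phenylhexadeca-3,5-dienoic acid, via dimethylalkenylalane 15 (not isolated), via sodium iodopentenoate 16 (not isolated)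
Conditions: 10, Me3Al (2.5 equiv), Cp2ZrCl2 (20 mol %), CH2Cl2, 0 °C → rt, then evaporate volatiles; 14 (1.3 equiv), NaH, THF, 0 °C; combine in THF, ZnCl2, Pd2(dba)3 (2.5 mol %), P(2-furyl)3 (10 mol %), rt; cold 1 M HCl
Reagents that add atoms: trimethylaluminium, C[Al](C)C
Why: Negishi Zr‑catalysed carboalumination (syn Me–Al addition sets C6‑CH3 and 5E) followed by Pd/Zn Negishi alkenyl–alkenyl coupling with retention in both partners (3E from 14); using 14 as its carboxylate salt prevents protonolysis of the alane and suppresses α‑deprotonation, so the diene does not slip into conjugation with the carboxyl.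

Step 8
Reactants: 17 (3E,5E,8R,12S)-4,6,8,12-tetramethyl-16-phenylhexadeca-3,5-dienoic acid
Product: 18 2-[(3S,6R)-6-[(2R,6S)-2,6-dimethyl-10-phenyldecyl]-4,6-dimethyl-3,6-dihydro-1,2-dioxin-3-yl]acetic acid
Conditions: O2 (1 atm), tetraphenylporphyrin (0.5 mol %), CH2Cl2, 0 °C, visible light (λ > 495 nm); preparative HPLC (silica, hexane/EtOAc/0.1 % AcOH)
Reagents that add atoms: dioxygen, O=O
Why: Type‑II photooxygenation, a suprafacial [4+2] cycloaddition of singlet oxygen to the s‑cis conformer of the electron‑rich tetraalkyl diene, forms both C–O bonds at once and translates the 3E,5E geometry (both CH2 chains "outside") into the cis C3/C6 relationship including the quaternary centre, as known for closely related 4,6‑dialkyl‑3,5‑dienes; remote C8 gives no useful π‑facial bias, so 18 forms about 1:1 with its (3R,6S) diastereomer and is obtained pure by HPLC, which fixes the absolute configuration of the ring.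

Step 9
Reactants: 18 2-[(3S,6R)-6-[(2R,6S)-2,6-dimethyl-10-phenyldecyl]-4,6-dimethyl-3,6-dihydro-1,2-dioxin-3-yl]acetic acid
Product: 19 2-[(3S,4S,6R)-6-[(2R,6S)-2,6-dimethyl-10-phenyldecyl]-4,6-dimethyl-1,2-dioxan-3-yl]acetic acid (target)
Conditions: KO2CN=NCO2K (30 equiv, portions), AcOH (60 equiv, slow addition), MeOH–CH2Cl2 1:1, 0 °C → rt, 2–3 cycles
Reagents that add atoms: none
Why: Diimide reduction transfers H2 in a concerted syn fashion to C=C and leaves the O–O bond intact; the reagent approaches the face carrying only C3‑H and C6‑CH3, opposite to both CH2 chains, so C4‑CH3 ends up cis to the acetic acid chain (4S), and the minor 4‑epimer, a ring diastereomer, is removed on silica.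

## Compound list
1 | (S)-citronellyl bromide, (6S)-8-bromo-2,6-dimethyloct-2-ene | C[C@@H](CCC=C(C)C)CCBr | starting material
2 | (S)-3-bromo-2-methylpropan-1-ol | BrC[C@@H](C)CO | starting material
3 | (S)-citronellylmagnesium bromide | C[C@@H](CCC=C(C)C)CC[Mg]Br | intermediate
4 | chloromagnesium (S)-3-bromo-2-methylpropan-1-olate | BrC[C@@H](C)CO[Mg]Cl | intermediate
5 | (2R,6R)-2,6,10-trimethylundec-9-en-1-ol | C[C@@H](CCC=C(C)C)CCC[C@@H](C)CO | intermediate
6 | styrene | C=Cc1ccccc1 | starting material
7 | (2R,6R,9E)-2,6-dimethyl-10-phenyldec-9-en-1-ol | C[C@@H](CC/C=C/c1ccccc1)CCC[C@@H](C)CO | intermediate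
8 | (2R,6S)-2,6-dimethyl-10-phenyldecan-1-ol | C[C@@H](CCCCc1ccccc1)CCC[C@@H](C)CO | intermediate
9 | [(5S,9R)-10-iodo-5,9-dimethyldecyl]benzene | C[C@@H](CCCCc1ccccc1)CCC[C@@H](C)CI | intermediate
10 | [(5S,9R)-5,9-dimethyldodec-11-yn-1-yl]benzene | C[C@@H](CCCCc1ccccc1)CCC[C@@H](C)CC#C | intermediate
11 | pent-3-yn-1-ol | CC#CCCO | starting material
12 | (E)-alkenylzirconocene chloride of 11, O-zirconated (Zr on the methyl-bearing carbon, trans to the CH2CH2O chain) | C/C(=C\CCO[Zr](Cl)(C1C=CC=C1)C1C=CC=C1)[Zr](Cl)(C1C=CC=C1)C1C=CC=C1 | intermediate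
13 | (E)-4-iodopent-3-en-1-ol | I/C(C)=C/CCO | intermediate
14 | (E)-4-iodopent-3-enoic acid | I/C(C)=C/CC(=O)O | intermediate
15 | dimethyl[(1E,4R,8S)-2,4,8-trimethyl-12-phenyldodec-1-en-1-yl]alane | C[C@@H](CCCCc1ccccc1)CCC[C@@H](C)C/C(C)=C/[Al](C)C | intermediate
16 | sodium (E)-4-iodopent-3-enoate | I/C(C)=C/CC(=O)[O-].[Na+] | intermediate
17 | (3E,5E,8R,12S)-4,6,8,12-tetramethyl-16-phenylhexadeca-3,5-dienoic acid | C[C@@H](CCCCc1ccccc1)CCC[C@@H](C)C/C(C)=C/C(C)=C/CC(=O)O | intermediate
18 | 2-[(3S,6R)-6-[(2R,6S)-2,6-dimethyl-10-phenyldecyl]-4,6-dimethyl-3,6-dihydro-1,2-dioxin-3-yl]acetic acid | C[C@@H](CCCCc1ccccc1)CCC[C@@H](C)C[C@]1(C)C=C(C)[C@H](CC(=O)O)OO1 | intermediate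
19 | 2-[(3S,4S,6R)-6-[(2R,6S)-2,6-dimethyl-10-phenyldecyl]-4,6-dimethyl-1,2-dioxan-3-yl]acetic acid | C[C@@H](CCCCc1ccccc1)CCC[C@@H](C)C[C@]1(C)C[C@H](C)[C@H](CC(=O)O)OO1 | target

## Step count and risks
Total step count: 9. Longest linear sequence: 7 (steps 1, 2, 3, 4, 7, 8, 9). Steps 5 and 6 form the two‑step side branch.

**Most likely to fail, first: step 8.** Ene hydroperoxidation can compete with the [4+2] mode. The two π‑facial diastereomers form in equal amounts and may not separate as free acids.
- This fallback sets out from 17 and comes back at 19. It replaces chromatography by an enzymatic diastereomer resolution on neutral esters.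
- 17 is esterified with TMSCHN2 to methyl (3E,5E,8R,12S)-4,6,8,12-tetramethyl-16-phenylhexadeca-3,5-dienoate F4.
- Photooxygenation gives methyl 2-[(3S,6R)-6-[(2R,6S)-2,6-dimethyl-10-phenyldecyl]-4,6-dimethyl-3,6-dihydro-1,2-dioxin-3-yl]acetate F5, together with its 3R,6S isomer.
- Diimide reduction of the mixture gives methyl 2-[(3S,4S,6R)-6-[(2R,6S)-2,6-dimethyl-10-phenyldecyl]-4,6-dimethyl-1,2-dioxan-3-yl]acetate F6.
- A hydrolase is then used in pH 7 buffer/MTBE (screen Candida antarctica lipase B, Burkholderia cepacia lipase, Candida rugosa lipase and pig liver esterase). It should cleave only one ring configuration of these β‑peroxy esters.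
- This gives 19 directly. If the enzyme prefers the other isomer, it leaves pure F6, which LiOH in THF–H2O converts into 19.

**Second: step 9.** The trisubstituted ring alkene reacts slowly with diimide, and the face selectivity is only sterically biased.

**Third: step 7.** This is a one‑pot carboalumination and alkenyl–alkenyl coupling with an unprotected carboxylate and a hindered 2‑iodoalkene.
- This fallback sets out from 10 and comes back at 17. It builds the 3E bond by vinylic C–O activation instead of C–I activation.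
- Alane 15 is quenched with I2 to give [(5S,9R,11E)-12-iodo-5,9,11-trimethyldodec-11-en-1-yl]benzene F1.
- Stille coupling with commercial tributyl(4,5-dihydrofuran-2-yl)stannane (Pd(PPh3)4, CuI, DMF) gives 5-[(1E,4R,8S)-2,4,8-trimethyl-12-phenyldodec-1-en-1-yl]-2,3-dihydrofuran F2.
- Ni‑catalysed ring‑opening methylation follows (MeMgBr, NiCl2(PPh3)2, toluene, 80 °C; Wenkert type, retention at the vinylic carbon). It places CH3 cis to the CH2CH2O chain and gives (3E,5E,8R,12S)-4,6,8,12-tetramethyl-16-phenylhexadeca-3,5-dien-1-ol F3.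
- TEMPO/PhI(OAc)2 in MeCN–H2O oxidises F3 to 17.

## Further compounds
F1 | step 7 | [(5S,9R,11E)-12-iodo-5,9,11-trimethyldodec-11-en-1-yl]benzene | C[C@@H](CCCCc1ccccc1)CCC[C@@H](C)C/C(C)=C/I
F2 | step 7 | 5-[(1E,4R,8S)-2,4,8-trimethyl-12-phenyldodec-1-en-1-yl]-2,3-dihydrofuran | C[C@@H](CCCCc1ccccc1)CCC[C@@H](C)C/C(C)=C/C1=CCCO1
F3 | step 7 | (3E,5E,8R,12S)-4,6,8,12-tetramethyl-16-phenylhexadeca-3,5-dien-1-ol | C[C@@H](CCCCc1ccccc1)CCC[C@@H](C)C/C(C)=C/C(C)=C/CCO
F4 | step 8 | methyl (3E,5E,8R,12S)-4,6,8,12-tetramethyl-16-phenylhexadeca-3,5-dienoate | C[C@@H](CCCCc1ccccc1)CCC[C@@H](C)C/C(C)=C/C(C)=C/CC(=O)OC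
F5 | step 8 | methyl 2-[(3S,6R)-6-[(2R,6S)-2,6-dimethyl-10-phenyldecyl]-4,6-dimethyl-3,6-dihydro-1,2-dioxin-3-yl]acetate | C[C@@H](CCCCc1ccccc1)CCC[C@@H](C)C[C@]1(C)C=C(C)[C@H](CC(=O)OC)OO1
F6 | step 8 | methyl 2-[(3S,4S,6R)-6-[(2R,6S)-2,6-dimethyl-10-phenyldecyl]-4,6-dimethyl-1,2-dioxan-3-yl]acetate | C[C@@H](CCCCc1ccccc1)CCC[C@@H](C)C[C@]1(C)C[C@H](C)[C@H](CC(=O)OC)OO1
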